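(The earlier runs and the new flask stem from a simulated flask for an exercise; noise was put on by code.)

Counted in percent of the substrate charged, the readings of the noon run and the autumn run are target made, and I held them against what the reagent charge allows.

| flask | substrate | reagent | capture agent | temperature | remark | time |
|---|---|---|---|---|---|---|
| noon | 41 mM | 24.6 mM | 12.3 mM | 25 °C | the very flask that is asked about, followed so far |  |
| autumn | 41 mM | 24.6 mM | 12.3 mM | 31 °C | run made earlier |  |
| flask | 41 mM | 24.6 mM | 12.3 mM | 25 °C |  | 80 min |

- noon (time / min: target / %): 8.00: 37; 25.0: 52; 40.0: 57; 60.0: 56
- autumn (time / min: target / %): 8.00: 43; 25.0: 59; 40.0: 60; 60.0: 59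

(standard deviation of a reading: 1.5 percentage points)

- south-west: at 80 min take out 90% of the target then present, then wait 2.5 h
- east: change nothing and wait 2.5 h more
- west: at 80 min raise the temperature by 20 K, then wait 2.5 h
- north: at 80 min add reagent, 100% of the amount charged, then wait 2.5 h

- target, in percent of the substrate first charged, at 80 min
- which option adds most target ("none" when 2 percentage points or less is all one gets) (south-west / east / west / north / none)
- target present, with what was taken out counted in, in percent of the substrate first charged, after west
- target present, with what was taken out counted in, in percent of the substrate first charged, after north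

- removed target is counted in
- additions bring no volume worth counting

1. Reagent charge. With 24.6 mM of reagent on 41 mM of substrate, c(reagent)/c(substrate) was 60.0%: the ceiling, the target that the reagent charge allows at one reagent per substrate. The one-to-one count was my assumption. Reagent, the smaller charge, was then the limiting reagent, and the substrate left over was 40.0%.

2. Time (east). The noon run read 57% at 40.0 min and 56% at 60.0 min, a step of 1 percentage point, smaller than the scatter. So I took their mean, 56.5%, for the flask at 80 min and expected nothing from waiting. That stood 3.5 points under the ceiling.

3. Removal (south-west). Taking out target helps a step that runs back, but the noon readings showed no rise to pull on, so I expected what waiting gives.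

4. Temperature (west). The autumn run read 60% at 40.0 min, higher than the noon run and level with the ceiling. But that run was warm from the start, while west heats a flask already flat, so I kept 56.5%.

5. Reagent (north). Doubling the reagent raised the ceiling to 100%, and substrate became the limiting charge. The noon run's plateau over the ceiling was 0.942. That share of the 40.0% left, added to 56.5%, gave 94.2%. I took 2.5 h as enough, being longer than the noon run needed to flatten. So north was my choice.

The forecast gave 57.5% (55.5% to 59.5%), north as best, 59% after west (54% to 62%) and 90% after north (77% to 99%), holding that “Adding reagent lifts the ceiling”; its first and west values lay above mine and its north value below.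

The flask gave 57.3% at 80 min, 57.3% after west and 95.6% after north, which was best at 38 points gained. At 80.0 min the flask held 2.66% as trapped intermediate. The ceiling 60.0% less the target is 2.7 points, the same amount.

    substrate + reagent → open intermediate (k = 4.40 M⁻¹ min⁻¹, Ea = 69.0 kJ mol⁻¹)
    open intermediate → target (k = 1.90 min⁻¹, Ea = 89.0 kJ mol⁻¹)
    open intermediate + capture agent → trapped intermediate (k = 7.50 M⁻¹ min⁻¹, Ea = 59.0 kJ mol⁻¹)
    (constants at 25 °C)

On the neighbour charged with 160 mM of substrate, the ceiling came to 15.4%, leaving 84.6% of its substrate over. Computed, that neighbour gave 14.7% target with 84.6% substrate left.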